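The data stem from a simulated flask for substances that don't exist.

- The vessel was closed, stirred and isothermal, with gas held at 28 mM. I wanted the end state of grey and ochre.

| flask | starting material | partner | gas | remark | time |
|---|---|---|---|---|---|
| north-east | 0.11 M | 0.0432 M | 28 mM (held) | run made earlier |  |
| grey | 0.072 M | 0.0432 M | 28 mM (held) |  | 25 h |
| ochre | 0.072 M | 0.0432 M | 28 mM (held) |  | 10 h |

north-east run (percent of the starting material charged)

| time / min | target / % | starting material / % |
|---|---|---|
| 10.0 | 25 | 75 |
| 20.0 | 32 | 68 |
| 30.0 | 36 | 62 |
| 60.0 | 40 | 60 |
| 120 | 38 | 57 |

(readings scatter by 1.5 percentage points)

- the analysis behind the earlier runs scatters by 1.5 percentage points, standard deviation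
- at the start none of the gas is in solution
- a reading or a percentage of target counts all its forms, free or not

* which of the two there is more of at the end, grey (side product / target)
* which of the two there is more of at the end, ochre (side product / target)
* amount of target at the end, in percent of the starting material charged, grey
* amount of target at the end, in percent of the starting material charged, ochre

- In north-east, by 60.0 min, starting material had lost 0.0440 M, close to the 0.0432 M of partner charged. So I took partner as the limiting reagent, used one-to-one. The ratio of the charges there, 39.3%, lies between the last target readings, 40% and 38%.
- The partner charge had to be known well: in grey and ochre, 5% off moves that ratio by 3 percentage points. The starting material charge matters equally, in the opposite direction.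
- Time mattered little. North-east stalled by 60.0 min; ochre's 10 h is ten times that, more than the factor 1.53 by which its starting material charge is lower, and grey runs 25 h.
- The gas needed no precision: it stood at 28 mM in north-east, where target still reached the ratio, and at 28 mM in grey and ochre.
- I computed only a correction to the ratio. North-east's target fell 2 points between its last readings, while such a difference scatters by 2.1 points, so I set the correction to nil.
- For grey and ochre the ratio is 60.0%. I call it Y, partner charged over starting material charged, the ceiling on target. The rest of the charge, 40.0%, is less than Y, so I expected more target than side product in both.
- The forecast gave 40% in grey and 49% in ochre, with more target in grey and more target in ochre, on its reading of “slow loss, probably target reacting with leftover starting material”; my figures differ from these.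
- The flask gave 60.0% target in grey and 60.0% in ochre, against side product at 28.0% and 14.7%.

    starting material + rival reagent → side product (k = 0.0300 /M/min)
    gas ⇌ rival reagent, rate k2*(csat - [rival reagent]) (kL = 0.0210 /min)
    starting material + partner → target (k = 1.10 /M/min)
    crystals ⇌ target, rate k4*(cs4 - [target]) while solid is left; crystals form when [target] > cs4 (solubility = 25.0 mM, k = 1.20 /min)

- Target in grey stood at Y, 60.0%. A neighbour of grey, with partner cut to 0.026 M, has Y = 36.1%, and the rest of its charge, 63.9%, now exceeds Y, so the ordering test gives no assurance there. The neighbour gave 36.1% target at 25.0 h, with partner at 0% and starting material at 19.7%. Its side product reached 44.2%, more than its target.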